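**Plan**

1. Retrosynthetic cuts: the C19–O cinnamate bond; the C4–C18 methyl bond, back to a C3=C4 unsaturated C19 ester; then C1–C2 and C5–C10 together (retro-[4+2]); then C3–C4 (vinyl coupling), C4=C5 (olefination), C6–C7 and C9–C10 (two epoxide openings), down to myrcene.
2. Enabling feature: ring A (C1–C5, C10) is a six-membered ring fused to ring B along C5–C10, and C4 bears a carboxyl-level carbon (C19). With C3=C4 in place, ring A is a cyclohexene whose diene (C2=C3–C4=C5) and dienophile (C10=C1, carrying the angular C20 methyl) are already joined by the four ring-B atoms C6–C9, i.e. a deca-1,7,9-triene.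
3. Forward: myrcene supplies C7–C9 and C11–C17, side-chain diene included. The chain is extended at C9 (isopropenyl = C10, C1, C20), C7 (C6, C5), C5 (C4, C19) and C4 (C3, C2). One thermal cycloaddition then forms rings A and B together; C18, reduction at C19 and acylation finish.
4. Stereochemistry: C8 and C9 come from Sharpless asymmetric epoxidation and anti epoxide opening. C5 and C10 are relayed from C8/C9 through the chair-like tether of the cycloaddition. C4 comes from equatorial methylation of the ester enolate, anti to the C10 methyl. The cinnamate geometry is bought in.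

Key step: step 9

Remark on numbering: labdane numbering is used for all intermediates (C17 = CH3 on C8, C18 = CH3 on C4, C19 = carboxyl-derived carbon on C4, C20 = CH3 on C10).
Assumption: bromophosphonate 13, the α-bromo derivative of the common bis(2,2,2-trifluoroethyl) phosphonoacetate, is taken as a purchasable reagent.

**Step 1**
Reactants: 1 myrcene
Product: 2 (2E)-2-methyl-6-methylideneocta-2,7-dien-1-ol
Conditions: SeO2 (cat.), t-BuOOH, salicylic acid (cat.), CH2Cl2, 0 °C to rt
Reagents that add atoms: tert-butyl hydroperoxide, CC(C)(C)OO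
Why: Allylic oxidation with SeO2 (ene reaction then [2,3]-shift) should hydroxylate the (E)-methyl group of the electron-rich trisubstituted alkene and leave the conjugated diene alone, so C7 becomes the handle for chain extension.

**Step 2**
Reactants: 2 (2E)-2-methyl-6-methylideneocta-2,7-dien-1-ol
Product: 3 [(2R,3R)-2-methyl-3-(3-methylidenepent-4-en-1-yl)oxiran-2-yl]methanol
Conditions: Ti(Oi-Pr)4 (cat.), D-(−)-diethyl tartrate (cat.), t-BuOOH, 4 Å molecular sieves, CH2Cl2, −20 °C
Reagents that add atoms: tert-butyl hydroperoxide, CC(C)(C)OO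
Why: Sharpless asymmetric epoxidation is hydroxyl-directed, so only the allylic C8=C9 alkene reacts, and the D-(−)-tartrate ligand should deliver oxygen to the face that gives the (2R,3R) epoxide, fixing C8 and the precursor configuration of C9.

**Step 3**
Reactants: 3 [(2R,3R)-2-methyl-3-(3-methylidenepent-4-en-1-yl)oxiran-2-yl]methanol; 4 isopropenylmagnesium bromide
Product: 5 (2S,3R)-2-methyl-6-methylidene-3-(prop-1-en-2-yl)oct-7-ene-1,2-diol
Conditions: CuI (cat.), THF, −30 to 0 °C; aq. NH4Cl
Reagents that add atoms: none
Why: Copper-catalysed Grignard opening of a 2,3-epoxy alcohol should occur by SN2 attack at the only accessible epoxide carbon (C9, since C8 is fully substituted), so C9 is set by inversion while the C8–O bond and its configuration are kept.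

**Step 4**
Reactants: 5 (2S,3R)-2-methyl-6-methylidene-3-(prop-1-en-2-yl)oct-7-ene-1,2-diol
Product: 7 (2S)-2-methyl-2-[(3R)-2-methyl-6-methylideneocta-1,7-dien-3-yl]oxirane, via primary monotosylate 6 (not isolated)
Conditions: TsCl, Et3N, DMAP (cat.), CH2Cl2, 0 °C; then K2CO3, MeOH, rt
Reagents that add atoms: 4-methylbenzenesulfonyl chloride, Cc1ccc(cc1)S(Cl)(=O)=O (sulfonyl group in intermediate 6 only)
Why: Selective sulfonylation of the primary hydroxyl followed by intramolecular Williamson etherification by the tertiary alkoxide should close the terminal epoxide without touching the C8–O bond, so C8 keeps its configuration.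

**Step 5**
Reactants: 7 (2S)-2-methyl-2-[(3R)-2-methyl-6-methylideneocta-1,7-dien-3-yl]oxirane; 8 acetonitrile
Product: 10 (4R,5R)-4-methyl-8-methylidene-5-(prop-1-en-2-yl)-4-[(trimethylsilyl)oxy]dec-9-enenitrile, via lithium alkoxide 9 (not isolated)
Conditions: n-BuLi, THF, −78 °C (forms LiCH2CN from 8); add 7, −78 °C to rt; then Me3SiCl, 0 °C
Reagents that add atoms: chlorotrimethylsilane, C[Si](C)(C)Cl; n-butyllithium, [Li]CCCC (lithium in intermediate 9 only)
Why: SN2 opening of the 2,2-disubstituted epoxide at its CH2 terminus by lithioacetonitrile should add C6 and C5, and silylation of the resulting tertiary alkoxide in the same flask protects O-8 for the base-mediated olefination ahead.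

**Step 6**
Reactants: 10 (4R,5R)-4-methyl-8-methylidene-5-(prop-1-en-2-yl)-4-[(trimethylsilyl)oxy]dec-9-enenitrile
Product: 12 (4R,5R)-4-methyl-8-methylidene-5-(prop-1-en-2-yl)-4-[(trimethylsilyl)oxy]dec-9-enal, via N-aluminoimine 11 (not isolated)
Conditions: i-Bu2AlH, toluene, −78 °C; then aq. KNaC4H4O6 (potassium sodium tartrate), rt
Reagents that add atoms: water, O; diisobutylaluminium hydride, CC(C)C[AlH]CC(C)C (aluminium group in intermediate 11 only)
Why: Partial reduction of a nitrile with i-Bu2AlH should stop at the N-aluminoimine, which hydrolyses on work-up to the aldehyde, while the silyl ether and the alkenes are inert.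

**Step 7**
Reactants: 12 (4R,5R)-4-methyl-8-methylidene-5-(prop-1-en-2-yl)-4-[(trimethylsilyl)oxy]dec-9-enal; 13 methyl 2-[bis(2,2,2-trifluoroethoxy)phosphoryl]-2-bromoacetate
Product: 14 methyl (2E,6R,7R)-2-bromo-6-methyl-10-methylidene-7-(prop-1-en-2-yl)-6-[(trimethylsilyl)oxy]dodeca-2,11-dienoate
Conditions: KOt-Bu, 18-crown-6, THF, −78 °C
Reagents that add atoms: none
Why: Horner–Wadsworth–Emmons olefination with the electron-poor bis(trifluoroethyl) phosphonate under dissociating conditions (Still–Gennari-type kinetic control) should give the (E)-α-bromoacrylate, in which the C6 chain is cis to the ester and trans to bromine.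

**Step 8**
Reactants: 14 methyl (2E,6R,7R)-2-bromo-6-methyl-10-methylidene-7-(prop-1-en-2-yl)-6-[(trimethylsilyl)oxy]dodeca-2,11-dienoate; 15 tributyl(ethenyl)stannane
Product: 16 methyl (2Z,6R,7R)-2-ethenyl-6-methyl-10-methylidene-7-(prop-1-en-2-yl)-6-[(trimethylsilyl)oxy]dodeca-2,11-dienoate
Conditions: Pd2(dba)3 (cat.), tri(2-furyl)phosphine, CuI (cat.), NMP, 40 °C; product used without delay
Reagents that add atoms: none
Why: Stille coupling of an α-bromoacrylate proceeds with retention of alkene geometry, so the vinyl group (C3=C2) should end up trans to the C6 tether, the geometry the diene needs to reach its s-cis reactive conformation.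

**Step 9**
Reactants: 16 methyl (2Z,6R,7R)-2-ethenyl-6-methyl-10-methylidene-7-(prop-1-en-2-yl)-6-[(trimethylsilyl)oxy]dodeca-2,11-dienoate
Product: 17 methyl 8α-[(trimethylsilyl)oxy]-18-norlabda-3,13(16),14-trien-19-oate (5R,8R,9R,10S)
Conditions: toluene (high dilution), BHT, sealed tube, 170 °C
Reagents that add atoms: none
Why: A concerted, suprafacial thermal [4+2] cycloaddition joins the 2-carbomethoxy diene (C2=C3–C4=C5) to the unactivated 1,1-disubstituted alkene C10=C1, i.e. a type 1 intramolecular Diels–Alder reaction of a deca-1,7,9-triene, whose closest precedent is the thermal cyclisation of ester-substituted decatrienes to angularly methylated octalins. Ring A is closed as the new cyclohexene by both forming bonds (C1–C2 and C5–C10), and ring B is closed by the C5–C10 bond alone, in the fused mode, through a chair-like arrangement of the four-atom tether C6–C9. C10 and C5 are set by relay from C8/C9: the tether should adopt the chair in which the C9 side chain and the bulky C8 silyloxy group are equatorial, so that C9–H lies next to the C1 methylene (least allylic strain) and C5 bonds to C10 anti to the C9 side chain. The diene geometry (tether trans to the vinyl group), combined with the tether-exo, methyl-endo arrangement, then gives the trans ring fusion (5α-H, 10β-CH3). The step needs trans over cis fusion and one of the two tether chairs; the equatorial preferences above should secure these, helped by the C4 ester, which is cis to C6 and forces C7 out of the diene plane, while regiochemistry is fixed by the tether length. The side-chain diene can reach the isopropenyl group or the enoate only in bridged or medium-ring modes and should not compete at high dilution.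

**Step 10**
Reactants: 17 methyl 8α-[(trimethylsilyl)oxy]-18-norlabda-3,13(16),14-trien-19-oate (5R,8R,9R,10S)
Product: 19 methyl 8α-[(trimethylsilyl)oxy]labda-13(16),14-dien-19-oate (4S,5R,8R,9R,10S), via lithium ester enolate 18 (not isolated)
Conditions: LiBH(s-Bu)3, THF, −78 °C; then MeI, DMPU, −78 to 0 °C
Reagents that add atoms: iodomethane, CI; lithium tri-sec-butylborohydride, [Li+].CCC(C)[BH-](C(C)CC)C(C)CC (lithium in intermediate 18 only)
Why: Conjugate reduction–enolate alkylation: hydride should add to C3 of the enoate to give the C4 ester enolate regiospecifically, and iodomethane should approach from the equatorial α-face, away from the 1,3-diaxial C20 methyl, placing C18 α and the ester β-axial (4S) while the isolated diene is untouched.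

**Step 11**
Reactants: 19 methyl 8α-[(trimethylsilyl)oxy]labda-13(16),14-dien-19-oate (4S,5R,8R,9R,10S)
Product: 21 labda-13(16),14-diene-8α,19-diol (4S,5R,8R,9R,10S), via silyl ether alcohol 20 (not isolated)
Conditions: LiAlH4, THF, 0 °C to reflux; H2O, aq. NaOH work-up; then PPTS (cat.), MeOH, rt
Reagents that add atoms: none
Why: Hydride reduction of the hindered neopentyl ester gives the C19 primary alcohol, and mild acid-catalysed methanolysis then removes the tertiary trimethylsilyl ether without touching the diene or any stereocenter.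

**Step 12**
Reactants: 21 labda-13(16),14-diene-8α,19-diol (4S,5R,8R,9R,10S); 22 (2E)-3-(4-methoxyphenyl)prop-2-enoic acid
Product: 23 8α-hydroxylabda-13(16),14-dien-19-yl (2E)-3-(4-methoxyphenyl)prop-2-enoate (4S,5R,8R,9R,10S)
Conditions: DCC, DMAP (cat.), CH2Cl2, 0 °C to rt
Reagents that add atoms: none
Why: Steglich esterification should acylate the primary C19 hydroxyl selectively, because the tertiary, axially flanked C8 hydroxyl is far less reactive, and the (E)-cinnamate geometry is carried over unchanged.

**Compound list**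

1 | myrcene (7-methyl-3-methylideneocta-1,6-diene) | C=CC(=C)CCC=C(C)C | starting material
2 | (2E)-2-methyl-6-methylideneocta-2,7-dien-1-ol | C=CC(=C)CC/C=C(\C)CO | intermediate
3 | [(2R,3R)-2-methyl-3-(3-methylidenepent-4-en-1-yl)oxiran-2-yl]methanol | OC[C@@]1(C)O[C@@H]1CCC(=C)C=C | intermediate
4 | isopropenylmagnesium bromide (prop-1-en-2-ylmagnesium bromide) | C=C(C)[Mg]Br | starting material
5 | (2S,3R)-2-methyl-6-methylidene-3-(prop-1-en-2-yl)oct-7-ene-1,2-diol | OC[C@@](C)(O)[C@@H](C(C)=C)CCC(=C)C=C | intermediate
6 | (2S,3R)-2-hydroxy-2-methyl-6-methylidene-3-(prop-1-en-2-yl)oct-7-en-1-yl 4-methylbenzenesulfonate | Cc1ccc(cc1)S(=O)(=O)OC[C@@](C)(O)[C@@H](C(C)=C)CCC(=C)C=C | intermediate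
7 | (2S)-2-methyl-2-[(3R)-2-methyl-6-methylideneocta-1,7-dien-3-yl]oxirane | C1O[C@@]1(C)[C@@H](C(C)=C)CCC(=C)C=C | intermediate
8 | acetonitrile | CC#N | starting material
9 | lithium (4R,5R)-1-cyano-3-methyl-7-methylidene-4-(prop-1-en-2-yl)non-8-en-3-olate (lithium alkoxide of the hydroxy nitrile) | N#CCC[C@@](C)([O-])[C@@H](C(C)=C)CCC(=C)C=C.[Li+] | intermediate
10 | (4R,5R)-4-methyl-8-methylidene-5-(prop-1-en-2-yl)-4-[(trimethylsilyl)oxy]dec-9-enenitrile | N#CCC[C@@](C)(O[Si](C)(C)C)[C@@H](C(C)=C)CCC(=C)C=C | intermediate
11 | N-(diisobutylalumanyl)imine of aldehyde 12 | CC(C)C[Al](CC(C)C)N=CCC[C@@](C)(O[Si](C)(C)C)[C@@H](C(C)=C)CCC(=C)C=C | intermediate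
12 | (4R,5R)-4-methyl-8-methylidene-5-(prop-1-en-2-yl)-4-[(trimethylsilyl)oxy]dec-9-enal | O=CCC[C@@](C)(O[Si](C)(C)C)[C@@H](C(C)=C)CCC(=C)C=C | intermediate
13 | methyl 2-[bis(2,2,2-trifluoroethoxy)phosphoryl]-2-bromoacetate | COC(=O)C(Br)P(=O)(OCC(F)(F)F)OCC(F)(F)F | starting material
14 | methyl (2E,6R,7R)-2-bromo-6-methyl-10-methylidene-7-(prop-1-en-2-yl)-6-[(trimethylsilyl)oxy]dodeca-2,11-dienoate | COC(=O)/C(Br)=C\CC[C@@](C)(O[Si](C)(C)C)[C@@H](C(C)=C)CCC(=C)C=C | intermediate
15 | tributyl(ethenyl)stannane | C=C[Sn](CCCC)(CCCC)CCCC | starting material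
16 | methyl (2Z,6R,7R)-2-ethenyl-6-methyl-10-methylidene-7-(prop-1-en-2-yl)-6-[(trimethylsilyl)oxy]dodeca-2,11-dienoate | COC(=O)/C(C=C)=C\CC[C@@](C)(O[Si](C)(C)C)[C@@H](C(C)=C)CCC(=C)C=C | intermediate
17 | methyl 8α-[(trimethylsilyl)oxy]-18-norlabda-3,13(16),14-trien-19-oate (5R,8R,9R,10S) = methyl (4aS,5R,6R,8aR)-4a,6-dimethyl-5-(3-methylidenepent-4-en-1-yl)-6-[(trimethylsilyl)oxy]-3,4,4a,5,6,7,8,8a-octahydronaphthalene-1-carboxylate | C=CC(=C)CC[C@@H]1[C@@]2(C)CCC=C(C(=O)OC)[C@@H]2CC[C@@]1(C)O[Si](C)(C)C | intermediate
18 | lithium ester enolate at C4/C19 of the 3,4-dihydro derivative of 17 (5R,8R,9R,10S) | C=CC(=C)CC[C@@H]1[C@@]2(C)CCCC(=C([O-])OC)[C@@H]2CC[C@@]1(C)O[Si](C)(C)C.[Li+] | intermediate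
19 | methyl 8α-[(trimethylsilyl)oxy]labda-13(16),14-dien-19-oate (4S,5R,8R,9R,10S) | C=CC(=C)CC[C@@H]1[C@@]2(C)CCC[C@](C)(C(=O)OC)[C@@H]2CC[C@@]1(C)O[Si](C)(C)C | intermediate
20 | 8α-[(trimethylsilyl)oxy]labda-13(16),14-dien-19-ol (4S,5R,8R,9R,10S), present as its alkoxyaluminate before work-up | C=CC(=C)CC[C@@H]1[C@@]2(C)CCC[C@](C)(CO)[C@@H]2CC[C@@]1(C)O[Si](C)(C)C | intermediate
21 | labda-13(16),14-diene-8α,19-diol (4S,5R,8R,9R,10S) | C=CC(=C)CC[C@@H]1[C@@]2(C)CCC[C@](C)(CO)[C@@H]2CC[C@@]1(C)O | intermediate
22 | (2E)-3-(4-methoxyphenyl)prop-2-enoic acid (trans-4-methoxycinnamic acid) | COc1ccc(/C=C/C(O)=O)cc1 | starting material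
23 | 8α-hydroxylabda-13(16),14-dien-19-yl (2E)-3-(4-methoxyphenyl)prop-2-enoate (4S,5R,8R,9R,10S) | C=CC(=C)CC[C@@H]1[C@@]2(C)CCC[C@](C)(COC(=O)/C=C/c3ccc(OC)cc3)[C@@H]2CC[C@@]1(C)O | target

**Step count and risks**

Total step count: 12. Longest linear sequence: 12 steps (from myrcene 1 to 23).

Steps most likely to fail:

1. Step 9. The risk is loss of diastereocontrol: the two chair-like tether arrangements (C9 chain equatorial or axial) and the trans- and cis-fusing geometries may compete, and the electron-poor diene may dimerise before it cyclises. Fallback, setting out from 16 and returning at 17: the silyl ether would be cleaved (PPTS, MeOH) to give the hydroxy triene F1. Iodoetherification (I2, NaHCO3, MeCN, 0 °C) of the C8 hydroxyl onto C13 of the side-chain diene would give the tetrahydropyranyl iodo ether F2 as a pair of C13 epimers. In F2 a temporary six-membered ether ring spans O-8 and C-11, which can only be bridged when both are equatorial on the forming ring B; this removes the competing chair and masks the spectator diene. Thermolysis (toluene, BHT, 160–170 °C, dark) should then give the cycloadduct F3. Reductive β-elimination (Zn, AcOH, EtOH) would reopen the ether and restore both the C13(16) methylene and the C8 hydroxyl in the hydroxy ester F4, and Me3SiOTf with 2,6-lutidine would return 17.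

2. Step 10. The risk is competing 1,2-hydride delivery to the ester, incomplete conjugate reduction, or sluggish and poorly face-selective C-methylation of the borane-bound enolate. Fallback, setting out from 17 and returning at 19: reduction and alkylation are separated. Catalytic copper hydride (Cu(OAc)2, 1,2-bis(diphenylphosphino)benzene, tetramethyldisiloxane, t-BuOH, toluene) would give the saturated ester F5 as a mixture of C4 epimers. Its enolate, made by deprotonation (LiN(i-Pr)2, THF, −78 °C), would be methylated with MeI in the presence of DMPU on the same equatorial face to give 19.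

3. Step 3. The risk is attack at the wrong carbon after base-induced epoxide migration (Payne-type), or slow transfer of the alkenyl group from copper to the hindered epoxide carbon. Fallback, setting out from 3 and returning at 5: the epoxy alcohol would be opened at C9, with the same inversion, by an alkynylalane (Et2AlC≡CSiMe3, toluene, 0 °C), a reagent class that reliably attacks the distal carbon of 2,3-epoxy alcohols, to give the silylalkynyl diol F6. K2CO3 in MeOH would give the terminal alkynyl diol F7, and zirconium-catalysed methylalumination (Me3Al, Cp2ZrCl2, CH2Cl2) followed by protonolysis would turn the ethynyl group into the isopropenyl group of 5.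

**Further compounds**

F1 | step 9 | methyl (2Z,6R,7R)-2-ethenyl-6-hydroxy-6-methyl-10-methylidene-7-(prop-1-en-2-yl)dodeca-2,11-dienoate | COC(=O)/C(C=C)=C\CC[C@@](C)(O)[C@@H](C(C)=C)CCC(=C)C=C
F2 | step 9 | methyl (2Z)-2-ethenyl-5-[(2R,3R)-6-ethenyl-6-(iodomethyl)-2-methyl-3-(prop-1-en-2-yl)oxan-2-yl]pent-2-enoate (both epimers at C6 of the oxane) | COC(=O)/C(C=C)=C\CC[C@@]1(C)OC(CI)(C=C)CC[C@@H]1C(C)=C
F3 | step 9 | methyl 8α,13-epoxy-16-iodo-18-norlabda-3,14-dien-19-oate (5R,8R,9R,10S; both C13 epimers) | C=CC3(CI)CC[C@@H]1[C@@]2(C)CCC=C(C(=O)OC)[C@@H]2CC[C@@]1(C)O3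
F4 | step 9 | methyl 8α-hydroxy-18-norlabda-3,13(16),14-trien-19-oate (5R,8R,9R,10S) | C=CC(=C)CC[C@@H]1[C@@]2(C)CCC=C(C(=O)OC)[C@@H]2CC[C@@]1(C)O
F5 | step 10 | methyl 8α-[(trimethylsilyl)oxy]-18-norlabda-13(16),14-dien-19-oate (5S,8R,9R,10S; both C4 epimers) | C=CC(=C)CC[C@@H]1[C@@]2(C)CCCC(C(=O)OC)[C@@H]2CC[C@@]1(C)O[Si](C)(C)C
F6 | step 3 | (2S,3R)-2-methyl-6-methylidene-3-[(trimethylsilyl)ethynyl]oct-7-ene-1,2-diol | OC[C@@](C)(O)[C@@H](C#C[Si](C)(C)C)CCC(=C)C=C
F7 | step 3 | (2S,3R)-3-ethynyl-2-methyl-6-methylideneoct-7-ene-1,2-diol | OC[C@@](C)(O)[C@@H](C#C)CCC(=C)C=C
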